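## The problem

Hansforester I 26 is an open-chain oligoester built from four hydroxy acids. A terminal (R)-3-hydroxybutanoic acid, a 2,4-dihydroxy-6-(2-hydroxypropyl)benzoic acid (ring A), a second (R)-3-hydroxybutanoic acid and a 2,4-dihydroxy-6-(4-hydroxy-2-oxopentyl)benzoic acid (ring B; side chain C8 benzylic CH2, C9 ketone, C10, C11 carbinol) are joined head to tail by three ester bonds, with nothing fused or bridged. Two of these bonds are esters of 2,6-disubstituted benzoic acids with secondary alcohols, the hardest kind to make by direct acylation; the third is an ordinary aliphatic ester. The four stereocentres are all (R) methyl carbinol carbons and lie at least five atoms apart, so none can steer another; each must come from the chiral pool and be carried through untouched. Both butanoate units are β-acyloxy carbonyl compounds, which expel the aryl carboxylate by β-elimination once their α-carbon is enolised or their acyl group is strongly activated. On ring A the side-chain oxygen, whenever free, can close a six-membered lactone onto the benzoate; on ring B the C9 ketone can enolise towards the ester (isocoumarin) or lose the C11 oxygen. The acid, the four phenols and the β-hydroxy ketone therefore have to be released together, under neutral conditions, at the very end. The feature that opens the key step is ring A itself: C1 carboxylate, C2 and C4 oxygens and the C6 chain are the pattern of a 2,4-dioxocyclohexane-1-carboxylate minus two hydrogens, so C1–C3 plus the ester can come from an acetoacetate and C4–C6 plus the side chain from an enoate.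

## Retrosynthesis

**26 to 25.** All six O–H groups (four phenols, the acid, C11–OH) are traced back to benzyl ethers or a benzyl ester in 25. Six O–benzyl bonds are cut in one hydrogenolysis, the only deprotection that touches neither the β-acyloxy esters nor the β-hydroxy ketone. The price is that every earlier step must tolerate benzyl groups and that the substrate of the last step must carry no sulfur-containing group.

**25 to 14 and 24.** The acyl–O bond between the ring A side-chain oxygen and the middle butanoate is cut. Of the three ester bonds it is the only unhindered one, and it divides the molecule into halves of similar size, alcohol 14 and acid 24. Cutting at either aryl ester instead would require activating a 2,6-disubstituted benzoic acid on a large fragment. The forward step must acylate a secondary alcohol without β-elimination from the activated acid and without lactonisation of 14.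

**14 to 13 to 12.** The side-chain oxygen is kept as a silyl ether and the phenols as benzyl ethers, so that only the side chain is freed before the coupling. Desilylation has to be acidic, because an alkoxide at this position would attack the neighbouring benzoate.

**12 to 11.** Ring A is taken back to its dihydro form, the 2,4-dioxocyclohexanecarboxylate 11. The benzoate ester is then no longer an aryl ester to be forged but the ester of a β-keto ester. The forward reaction must remove two hydrogens without harming a silyl ether or a benzyl ester.

**11 to 5 and 9 (key disconnection).** Ring bonds C1–C6 and C3–C4 are cut, giving acetoacetate 5 and enoate 9 by way of the open Michael adduct 10. This is preferred over any cut through the aryl ester because 5 carries the hindered ester ready-made and 9 carries the side-chain stereocentre. Both precursors are acyclic and achiral apart from one chiral-pool carbinol each. The forward step must give conjugate addition before acyl transfer and must not enolise any ester.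

**5 to 2 and 3; 2 to 1; 9 to 7 and 8; 7 to 6.** The acetoacetate is cut at its ester C–O bond into benzyl (R)-3-hydroxybutanoate 2 and dioxinone 3, the source of acetylketene 4; 2 comes from the methyl ester 1. The enoate is cut at its C2–C3 double bond into silyl ether 7 and methyl acrylate 8 (cross-metathesis), and 7 comes from (R)-pent-4-en-2-ol 6. This is one step shorter than reduction and olefination of a silyloxybutanoate.

**24 to 23 to 21.** The carboxyl group of the middle butanoate is traced to the terminal alkene of a pent-4-en-2-yl ester, by way of aldehyde 23 and diol 22. A carboxyl or ester here would be enolised by the strong base needed for the next disconnection and would expel the benzoate; an alkene has no acidic α-hydrogen. The cost is two oxidation steps.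

**21 to 20 and 16.** The C8–C9 bond is cut into the benzylic anion of orsellinate 20 and Weinreb amide 16, which carries C11. The alternative cut at C9–C10 would need a stereoselective aldol reaction. The forward step needs a base strong enough for lateral lithiation and an acyl donor that stops at the ketone stage.

**20 to 19 to 17 and 18; 16 to 15 to 1.** The ring B aryl ester is cut at the alkyl C–O bond into orsellinic acid 17 and (S)-pent-4-en-2-ol 18, joined with inversion. With a simple alcohol this is a reliable way to a hindered benzoate. It is not open to ring A, whose alcohol partner would be a β-hydroxy ester and whose acid would need its side chain installed first. Amide 16 comes from 1 through benzyl ether 15. Ring B is bought as the arene rather than annulated because an enoate bearing the C9 ketone would have a doubly activated C8 methylene.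

## Roads not taken

**Alternative 1:** The ring B side chain is cut at C8–C9 and C9–C10 around a dithiane carbon. In the forward step 2-(tert-butyldimethylsilyl)-1,3-dithiane A1, after lithiation at C2, opens (R)-propylene oxide A2 at its CH2 group, HMPA triggers a 1,4-shift of silicon from carbon to oxygen, and the regenerated dithiane anion is alkylated by the benzylic bromide A3 to give aryl bromide A4.
- Merits: the three components A1, A2 and A3 are joined in one flask, C11 comes from epoxide A2, the cheapest chiral building block available for it, and C9 arrives masked with C11–O protected. In that respect it is better than the chosen lateral acylation (step 13), after which the ketone is free and can enolise towards the ester.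
- Weak points: it solves a side chain only. A4 must still be carboxylated by bromine–lithium exchange and the resulting 2,6-disubstituted acid esterified with a β-hydroxy ester, the hardest bond of the target. The dithiane that A1 brings in must be removed oxidatively, next to electron-rich rings, before any hydrogenolysis, because sulfur poisons palladium. A3 needs its own multistep preparation.
- Comparison: the chosen plan gives up the masked ketone; in return neither aryl ester is made by activating a hindered benzoic acid, and no intermediate ever carries a sulfur-containing group.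

**Alternative 2:** Ring A is cut at C1–C2 and C5–C6. The ynoate ester A5 and the bis(silyloxy)diene A6 would undergo a thermal Diels–Alder reaction, the bridged adduct would extrude its gem-dimethyl two-carbon bridge, and acidic work-up would free the resorcinol A7, which is identical with 12.
- Merits: the ring is formed at the aromatic oxidation level, so the least secure step of the chosen plan (step 6) disappears. No base is present, so neither β-elimination nor silanolate loss can occur. On these two counts the cycloaddition is the better road.
- Weak points: A5 must be made by carboxylating a silyloxypentyne and coupling the 2-ynoic acid with 2, an activation prone to conjugate addition. Internal β-alkyl ynoates need temperatures well above 120 °C with this diene, where the β-acyloxy ester can undergo thermal syn-elimination and the silyl enol ethers migrate.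
- Comparison: step counts to 12 are about equal. The chosen plan offers cheap fragments, each made in two steps, a neutral acetoacetylation in place of an acid activation, and nothing hotter than 120 °C.

**Alternative 3:** Ring B is formed last, on the assembled alcohol, by cutting its ester C–O bond and ring bond C1–C6. Heating the diketo-dioxinone A8 with alcohol A9 would unmask an acylketene that the alcohol captures; Cs2CO3 and then acid would close and dehydrate the ring to A10.
- Merits: it is the most convergent plan. The hindered ring B ester arises by ketene capture, with no Mitsunobu reaction, no masked carboxyl group and no oxidant. Here it is clearly better than the chosen ring B sequence of seven steps.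
- Weak points: A8 is a sensitive polycarbonyl chain that needs several steps. A9 holds two β-acyloxy ester links that would be exposed to about 100 °C and to Cs2CO3. The acid-mediated dehydration threatens the dioxolane and silyl ether. Three different deprotections would remain on the complete molecule. A9 has to be made from 14 in any case, so ring A still needs its own solution.
- Comparison: the chosen plan does all ring construction and aromatisation on small fragments and ends with one esterification and one hydrogenolysis; no base ever meets the assembled polyester.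

Key step: step 5

Assumption: 1, 6, 17 and 18 are taken as purchasable in high enantiomeric purity; 11 is expected as a mixture of ring diastereomers and keto–enol forms, which does not matter because step 6 removes both ring stereocentres.

## Route

Step 1
Reactants: 1 methyl (R)-3-hydroxybutanoate
Product: 2 benzyl (R)-3-hydroxybutanoate
Conditions: BnOH (excess), Ti(OEt)4 (cat.), 110 °C, MeOH distilled off
Reagents that add atoms: benzyl alcohol, OCc1ccccc1
Why: Titanate-catalysed transesterification runs under neutral conditions, so the β-hydroxy ester should neither dehydrate nor racemise; the carbinol centre is not involved.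

Step 2
Reactants: 2 benzyl (R)-3-hydroxybutanoate; 3 2,2,6-trimethyl-4H-1,3-dioxin-4-one
Product: 5 (R)-4-(benzyloxy)-4-oxobutan-2-yl 3-oxobutanoate, via acetylketene 4 (not isolated)
Conditions: toluene, 120 °C (sealed vessel or acetone distilled off)
Reagents that add atoms: none
Why: Thermal retro-[4+2] cleavage of the dioxinone releases acetylketene, which the secondary alcohol traps; this acetoacetylation needs no base or coupling reagent, so the β-oxygenated ester is not at risk.

Step 3
Reactants: 6 (R)-pent-4-en-2-ol
Product: 7 tert-butyldimethyl[(R)-pent-4-en-2-yloxy]silane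
Conditions: TBSCl, imidazole, DMF, rt
Reagents that add atoms: tert-butyldimethylsilyl chloride, CC(C)(C)[Si](C)(C)Cl
Why: Standard silylation of a secondary alcohol at oxygen; the stereocentre is untouched.

Step 4
Reactants: 7 tert-butyldimethyl[(R)-pent-4-en-2-yloxy]silane; 8 methyl acrylate (excess)
Product: 9 methyl (R,E)-5-[(tert-butyldimethylsilyl)oxy]hex-2-enoate
Conditions: second-generation Grubbs catalyst (H2IMes)(PCy3)Cl2Ru=CHPh (2 mol %), CH2Cl2, 40 °C
Reagents that add atoms: none
Why: Olefin cross-metathesis of an unhindered terminal alkene with an acrylate is selective for the cross product and for the (E)-enoate, with ethylene loss as the driving force.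

Step 5
Reactants: 5 (R)-4-(benzyloxy)-4-oxobutan-2-yl 3-oxobutanoate; 9 methyl (R,E)-5-[(tert-butyldimethylsilyl)oxy]hex-2-enoate
Product: 11 (R)-4-(benzyloxy)-4-oxobutan-2-yl 6-{(R)-2-[(tert-butyldimethylsilyl)oxy]propyl}-2,4-dioxocyclohexane-1-carboxylate, via Michael adduct 10 (not isolated)
Conditions: 5 (1.2 equiv), KOt-Bu (1.1 equiv), THF/t-BuOH, 0 °C; then 9, rt to 50 °C; cold 1 M HCl
Reagents that add atoms: none
Why: This is a Michael–Claisen annulation, the reaction type by which acetoacetates and crotonates give dihydroorsellinates. KOt-Bu is consumed completely in forming the C2 enolate of 5, which adds 1,4 to the β-carbon of 9 (ring bond C1–C6), and proton transfer through t-BuOH gives the enolate of adduct 10. The small equilibrium share of the methyl-ketone enolate then attacks the methyl ester (ring bond C3–C4) in a 6-(enolendo)-exo-trig closure, and loss of methoxide becomes irreversible because the new 1,3-dione is deprotonated at once. Ring carbons C1 and C6 become stereocentres without control (C1 is epimerisable, C6 sees only the remote silyloxy carbon), which is harmless since step 6 flattens both; the two (R) carbinol centres are not touched. The step needs conjugate addition before any acyl transfer, no γ-deprotonation of 9 (which would expel silanolate and give a sorbate), no β-elimination of the acyloxy group from the butanoate, and no ester exchange at the benzyl ester. These should be secured by keeping the base below one equivalent relative to 5, so that the strongest base present is a β-dicarbonyl enolate too weak to enolise a simple ester, by the non-nucleophilic tert-butoxide, and by the acidic dione, which neutralises each methoxide as it is released.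

Step 6
Reactants: 11 (R)-4-(benzyloxy)-4-oxobutan-2-yl 6-{(R)-2-[(tert-butyldimethylsilyl)oxy]propyl}-2,4-dioxocyclohexane-1-carboxylate
Product: 12 benzyl (R)-3-[(6-{(R)-2-[(tert-butyldimethylsilyl)oxy]propyl}-2,4-dihydroxybenzoyl)oxy]butanoate
Conditions: Pd(OCOCF3)2 (5 mol %), 2-(dimethylamino)pyridine (10 mol %), O2 (1 atm), DMSO, 80 °C
Reagents that add atoms: none
Why: Aerobic palladium-catalysed dehydrogenation of a cyclohexanone-type ring: a palladium enolate at C5 (or C1) undergoes β-hydride elimination towards C6 and the resulting dienone tautomerises to the resorcinol, with O2 reoxidising the metal. The acidic dione stands in for the sulfonic acid co-catalyst usually added, which should spare the silyl ether; the silyl group in turn shields the secondary alcohol from oxidation.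

Step 7
Reactants: 12 benzyl (R)-3-[(6-{(R)-2-[(tert-butyldimethylsilyl)oxy]propyl}-2,4-dihydroxybenzoyl)oxy]butanoate
Product: 13 benzyl (R)-3-[(2,4-bis(benzyloxy)-6-{(R)-2-[(tert-butyldimethylsilyl)oxy]propyl}benzoyl)oxy]butanoate
Conditions: BnBr, K2CO3, Bu4NI (cat.), DMF, rt to 40 °C
Reagents that add atoms: benzyl bromide, BrCc1ccccc1
Why: Williamson ether synthesis on both phenols; carbonate is basic enough for the phenols (including the hydrogen-bonded ortho one with gentle warming) but not for the α-hydrogens of the β-acyloxy ester.

Step 8
Reactants: 13 benzyl (R)-3-[(2,4-bis(benzyloxy)-6-{(R)-2-[(tert-butyldimethylsilyl)oxy]propyl}benzoyl)oxy]butanoate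
Product: 14 benzyl (R)-3-({2,4-bis(benzyloxy)-6-[(R)-2-hydroxypropyl]benzoyl}oxy)butanoate
Conditions: HF·pyridine, THF/pyridine, 0 °C to rt
Reagents that add atoms: none
Why: Fluoride-driven desilylation under weakly acidic conditions frees the alcohol without passing through an alkoxide, which would attack the neighbouring benzoate; benzyl ethers and esters are inert.

Step 9
Reactants: 1 methyl (R)-3-hydroxybutanoate
Product: 15 methyl (R)-3-(benzyloxy)butanoate
Conditions: benzyl 2,2,2-trichloroacetimidate, TfOH (cat.), CH2Cl2/cyclohexane, 0 °C to rt
Reagents that add atoms: benzyl 2,2,2-trichloroacetimidate, ClC(Cl)(Cl)C(=N)OCc1ccccc1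
Why: Acid-catalysed O-benzylation with the imidate avoids the basic conditions under which a β-hydroxy ester eliminates or undergoes retro-aldol cleavage; the C–O bond at the stereocentre is not broken.

Step 10
Reactants: 15 methyl (R)-3-(benzyloxy)butanoate
Product: 16 (R)-3-(benzyloxy)-N-methoxy-N-methylbutanamide
Conditions: MeNH(OMe)·HCl, i-PrMgCl, THF, −20 to 0 °C
Reagents that add atoms: N,O-dimethylhydroxylamine hydrochloride, CNOC.Cl
Why: Direct Weinreb amidation of an ester by the magnesium amide formed in the flask; at low temperature acyl substitution should outrun α-deprotonation, so the β-benzyloxy group stays.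

Step 11
Reactants: 17 2,4-dihydroxy-6-methylbenzoic acid (orsellinic acid); 18 (S)-pent-4-en-2-ol
Product: 19 (R)-pent-4-en-2-yl 2,4-dihydroxy-6-methylbenzoate
Conditions: P(3-ClC6H4)3, DIAD, toluene, 0 °C to rt
Reagents that add atoms: none
Why: Mitsunobu esterification activates the alcohol, not the hindered acid, and the carboxylate displaces the oxyphosphonium group with clean inversion, so (S)-18 gives the (R)-ester; the electron-poor phosphine favours the acid over the less acidic phenols.

Step 12
Reactants: 19 (R)-pent-4-en-2-yl 2,4-dihydroxy-6-methylbenzoate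
Product: 20 (R)-pent-4-en-2-yl 2,4-bis(benzyloxy)-6-methylbenzoate
Conditions: BnBr, K2CO3, DMF, 60 °C
Reagents that add atoms: benzyl bromide, BrCc1ccccc1
Why: Williamson ether synthesis on both phenols; this ester has no β-leaving group and tolerates the warming needed for the chelated ortho phenol.

Step 13
Reactants: 20 (R)-pent-4-en-2-yl 2,4-bis(benzyloxy)-6-methylbenzoate; 16 (R)-3-(benzyloxy)-N-methoxy-N-methylbutanamide
Product: 21 (R)-pent-4-en-2-yl 2,4-bis(benzyloxy)-6-[(R)-4-(benzyloxy)-2-oxopentyl]benzoate
Conditions: LiN(i-Pr)2 (2 equiv), THF, −78 °C; then 16, −78 °C; sat. NH4Cl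
Reagents that add atoms: none
Why: Lateral lithiation of an ortho-toluate ester gives a benzylic anion that acylates the Weinreb amide (C8–C9 bond); the chelated tetrahedral adduct holds until the quench, so the ketone is not attacked twice, and the secondary, doubly ortho-substituted ester resists self-condensation. The terminal alkene has no acidic hydrogen, and C11 is carried in unchanged.

Step 14
Reactants: 21 (R)-pent-4-en-2-yl 2,4-bis(benzyloxy)-6-[(R)-4-(benzyloxy)-2-oxopentyl]benzoate
Product: 23 (R)-4-oxobutan-2-yl 2,4-bis(benzyloxy)-6-[(R)-4-(benzyloxy)-2-oxopentyl]benzoate, via vicinal diol 22 (not isolated)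
Conditions: OsO4 (2 mol %), NaIO4, 2,6-lutidine, dioxane/H2O, rt
Reagents that add atoms: osmium tetroxide (oxygen carrier), O=[Os](=O)(=O)=O; sodium periodate (terminal oxidant), [Na+].[O-]I(=O)(=O)=O
Why: Lemieux–Johnson cleavage: dihydroxylation of the only alkene and periodate cleavage of the diol give the aldehyde under near-neutral conditions; lutidine suppresses side reactions and is too weak to promote β-elimination.

Step 15
Reactants: 23 (R)-4-oxobutan-2-yl 2,4-bis(benzyloxy)-6-[(R)-4-(benzyloxy)-2-oxopentyl]benzoate
Product: 24 (R)-3-({2,4-bis(benzyloxy)-6-[(R)-4-(benzyloxy)-2-oxopentyl]benzoyl}oxy)butanoic acid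
Conditions: NaClO2, NaH2PO4, 2-methylbut-2-ene (excess), t-BuOH/H2O, 0 °C to rt
Reagents that add atoms: sodium chlorite, [Na+].[O-]Cl=O
Why: Pinnick oxidation converts the aldehyde to the acid at about pH 4, where the β-acyloxy group does not eliminate; the alkene scavenger removes hypochlorous acid before it can chlorinate the electron-rich ring or the benzylic ketone.

Step 16
Reactants: 14 benzyl (R)-3-({2,4-bis(benzyloxy)-6-[(R)-2-hydroxypropyl]benzoyl}oxy)butanoate; 24 (R)-3-({2,4-bis(benzyloxy)-6-[(R)-4-(benzyloxy)-2-oxopentyl]benzoyl}oxy)butanoic acid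
Product: 25 benzyl (R)-3-({2,4-bis(benzyloxy)-6-[(R)-2-{[(R)-3-({2,4-bis(benzyloxy)-6-[(R)-4-(benzyloxy)-2-oxopentyl]benzoyl}oxy)butanoyl]oxy}propyl]benzoyl}oxy)butanoate
Conditions: EDC·HCl, DMAP (cat.), CH2Cl2, 0 °C to rt
Reagents that add atoms: none
Why: Steglich esterification of the only free hydroxyl with an unhindered aliphatic acid; the carbinol C–O bond is not broken, so (R) is retained, and low temperature with substoichiometric DMAP keeps β-elimination and lactonisation slow relative to acyl transfer.

Step 17
Reactants: 25 benzyl (R)-3-({2,4-bis(benzyloxy)-6-[(R)-2-{[(R)-3-({2,4-bis(benzyloxy)-6-[(R)-4-(benzyloxy)-2-oxopentyl]benzoyl}oxy)butanoyl]oxy}propyl]benzoyl}oxy)butanoate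
Product: 26 Hansforester I
Conditions: H2 (1 atm), Pd/C, EtOAc, rt
Reagents that add atoms: none
Why: Hydrogenolysis cleaves the four aryl benzyl ethers, the benzyl ester and the C11 benzyl ether in one neutral operation; the aryl and alkyl esters, the C9 alkyl ketone and all four stereocentres are not affected, and a non-nucleophilic solvent excludes ester exchange.

## Compound list

1 | methyl (R)-3-hydroxybutanoate | C[C@@H](O)CC(=O)OC | starting material
2 | benzyl (R)-3-hydroxybutanoate | C[C@@H](O)CC(=O)OCc1ccccc1 | intermediate
3 | 2,2,6-trimethyl-4H-1,3-dioxin-4-one | CC1=CC(=O)OC(C)(C)O1 | starting material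
4 | acetylketene | CC(=O)C=C=O | intermediate
5 | (R)-4-(benzyloxy)-4-oxobutan-2-yl 3-oxobutanoate | CC(=O)CC(=O)O[C@H](C)CC(=O)OCc1ccccc1 | intermediate
6 | (R)-pent-4-en-2-ol | C[C@@H](O)CC=C | starting material
7 | tert-butyldimethyl[(R)-pent-4-en-2-yloxy]silane | C[C@@H](O[Si](C)(C)C(C)(C)C)CC=C | intermediate
8 | methyl acrylate | C=CC(=O)OC | starting material
9 | methyl (R,E)-5-[(tert-butyldimethylsilyl)oxy]hex-2-enoate | C[C@@H](O[Si](C)(C)C(C)(C)C)C/C=C/C(=O)OC | intermediate
10 | (R)-4-(benzyloxy)-4-oxobutan-2-yl (5R)-2-acetyl-5-[(tert-butyldimethylsilyl)oxy]-3-(2-methoxy-2-oxoethyl)hexanoate (Michael adduct, C2/C3 unspecified) | C[C@@H](O[Si](C)(C)C(C)(C)C)CC(CC(=O)OC)C(C(C)=O)C(=O)O[C@H](C)CC(=O)OCc1ccccc1 | intermediate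
11 | (R)-4-(benzyloxy)-4-oxobutan-2-yl 6-{(R)-2-[(tert-butyldimethylsilyl)oxy]propyl}-2,4-dioxocyclohexane-1-carboxylate (ring C1/C6 unspecified) | C[C@@H](O[Si](C)(C)C(C)(C)C)CC1CC(=O)CC(=O)C1C(=O)O[C@H](C)CC(=O)OCc1ccccc1 | intermediate
12 | benzyl (R)-3-[(6-{(R)-2-[(tert-butyldimethylsilyl)oxy]propyl}-2,4-dihydroxybenzoyl)oxy]butanoate | C[C@@H](O[Si](C)(C)C(C)(C)C)Cc1cc(O)cc(O)c1C(=O)O[C@H](C)CC(=O)OCc1ccccc1 | intermediate
13 | benzyl (R)-3-[(2,4-bis(benzyloxy)-6-{(R)-2-[(tert-butyldimethylsilyl)oxy]propyl}benzoyl)oxy]butanoate | C[C@@H](O[Si](C)(C)C(C)(C)C)Cc1cc(OCc2ccccc2)cc(OCc2ccccc2)c1C(=O)O[C@H](C)CC(=O)OCc1ccccc1 | intermediate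
14 | benzyl (R)-3-({2,4-bis(benzyloxy)-6-[(R)-2-hydroxypropyl]benzoyl}oxy)butanoate | C[C@@H](O)Cc1cc(OCc2ccccc2)cc(OCc2ccccc2)c1C(=O)O[C@H](C)CC(=O)OCc1ccccc1 | intermediate
15 | methyl (R)-3-(benzyloxy)butanoate | C[C@@H](OCc1ccccc1)CC(=O)OC | intermediate
16 | (R)-3-(benzyloxy)-N-methoxy-N-methylbutanamide | C[C@@H](OCc1ccccc1)CC(=O)N(C)OC | intermediate
17 | 2,4-dihydroxy-6-methylbenzoic acid (orsellinic acid) | Cc1cc(O)cc(O)c1C(=O)O | starting material
18 | (S)-pent-4-en-2-ol | C[C@H](O)CC=C | starting material
19 | (R)-pent-4-en-2-yl 2,4-dihydroxy-6-methylbenzoate | Cc1cc(O)cc(O)c1C(=O)O[C@H](C)CC=C | intermediate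
20 | (R)-pent-4-en-2-yl 2,4-bis(benzyloxy)-6-methylbenzoate | Cc1cc(OCc2ccccc2)cc(OCc2ccccc2)c1C(=O)O[C@H](C)CC=C | intermediate
21 | (R)-pent-4-en-2-yl 2,4-bis(benzyloxy)-6-[(R)-4-(benzyloxy)-2-oxopentyl]benzoate | C[C@@H](OCc1ccccc1)CC(=O)Cc1cc(OCc2ccccc2)cc(OCc2ccccc2)c1C(=O)O[C@H](C)CC=C | intermediate
22 | (2R)-4,5-dihydroxypentan-2-yl 2,4-bis(benzyloxy)-6-[(R)-4-(benzyloxy)-2-oxopentyl]benzoate (C4 unspecified) | C[C@@H](OCc1ccccc1)CC(=O)Cc1cc(OCc2ccccc2)cc(OCc2ccccc2)c1C(=O)O[C@H](C)CC(O)CO | intermediate
23 | (R)-4-oxobutan-2-yl 2,4-bis(benzyloxy)-6-[(R)-4-(benzyloxy)-2-oxopentyl]benzoate | C[C@@H](OCc1ccccc1)CC(=O)Cc1cc(OCc2ccccc2)cc(OCc2ccccc2)c1C(=O)O[C@H](C)CC=O | intermediate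
24 | (R)-3-({2,4-bis(benzyloxy)-6-[(R)-4-(benzyloxy)-2-oxopentyl]benzoyl}oxy)butanoic acid | C[C@@H](OCc1ccccc1)CC(=O)Cc1cc(OCc2ccccc2)cc(OCc2ccccc2)c1C(=O)O[C@H](C)CC(=O)O | intermediate
25 | hexabenzyl-protected Hansforester I (full name in step 16) | C[C@H](Cc1cc(OCc2ccccc2)cc(OCc2ccccc2)c1C(=O)O[C@H](C)CC(=O)OCc1ccccc1)OC(=O)C[C@@H](C)OC(=O)c1c(OCc2ccccc2)cc(OCc2ccccc2)cc1CC(=O)C[C@@H](C)OCc1ccccc1 | intermediate
26 | Hansforester I | C[C@H](Cc1cc(O)cc(O)c1C(=O)O[C@H](C)CC(=O)O)OC(=O)C[C@@H](C)OC(=O)c1c(O)cc(O)cc1CC(=O)C[C@@H](C)O | target

## Step count and least certain steps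

Total: 17 steps. Longest linear sequence: 8 steps (1, 2, 5, 6, 7, 8, 16, 17; the enoate branch 3, 4, 5, 6, 7, 8, 16, 17 is equally long; the ring B branch has 7).

**Step 5 (key step).**
- What may go wrong: traces of free alkoxide may enolise 9 at C4 and expel the silyloxy group (vinylogous β-elimination); they may enolise the benzyl ester of 5, 10 or 11 and expel the β-acyloxy group; and the Michael addition may revert if ring closure is slow.
- Fallback, from 9 back to 12: commercial benzyl acetoacetate would be annulated with 9 under the same conditions to give benzyl 6-{(R)-2-[(tert-butyldimethylsilyl)oxy]propyl}-2,4-dioxocyclohexane-1-carboxylate F1, which has no β-acyloxy ester. Dehydrogenation as in step 6 would give benzyl 6-{(R)-2-[(tert-butyldimethylsilyl)oxy]propyl}-2,4-dihydroxybenzoate F2, and hydrogenolysis (H2, Pd/C) would give 6-{(R)-2-[(tert-butyldimethylsilyl)oxy]propyl}-2,4-dihydroxybenzoic acid F3. A Mitsunobu esterification as in step 11 with benzyl (S)-3-hydroxybutanoate F4 (from methyl (S)-3-hydroxybutanoate as in step 1) would then give 12 with inversion. The ring is built in the same way; only the butanoate is attached afterwards.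

**Step 6.**
- What may go wrong: catalyst turnover may stall because the dione holds divalent palladium as a stable diketonate; long heating may cleave the silyl ether, after which the freed alcohol can be oxidised or lactonise.
- Fallback, from 11 back to 14: bromination and dehydrobromination (Br2, DMF, 0 °C, then 80 °C), the classical aromatisation of this dione class. The hydrogen bromide formed is expected to remove the silyl group, giving benzyl (R)-3-({2,4-dihydroxy-6-[(R)-2-hydroxypropyl]benzoyl}oxy)butanoate F5. Its phenols would be benzylated selectively (BnBr, K2CO3, acetone, rt), since carbonate does not deprotonate the aliphatic alcohol. This reaches 14 directly and bypasses 12, 13 and step 8; exposure to acid and base would have to be kept short to limit lactonisation.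

**Step 13.**
- What may go wrong: the benzylic anion may deprotonate 16 at its α-carbon, with loss of benzyl oxide; the toluate anion may self-condense; and the ketone enolate may cyclise onto the neighbouring ester on warming.
- Fallback, from 1 and 20 back to 21: direct Weinreb amidation of 1 (as in step 10) would give (R)-3-hydroxy-N-methoxy-N-methylbutanamide F6. After deprotonation of its hydroxyl with one extra equivalent of LiN(i-Pr)2, the alkoxide is no leaving group and disfavours α-deprotonation. Acylation of the anion of 20 would give (R)-pent-4-en-2-yl 2,4-bis(benzyloxy)-6-[(R)-4-hydroxy-2-oxopentyl]benzoate F7, and acid-catalysed benzylation with the imidate of step 9 would give 21.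

**Step 16.**
- What may go wrong: the activated acyl derivative of 24 may lose the ring B carboxylate by β-elimination; 14 may lactonise onto its own benzoate under the basic acyl-transfer conditions; and slow acylation may divert the activated acid to an N-acylurea.
- Fallback, from 14 back to 25: the alcohol is activated instead of the acid. Mitsunobu reaction of 14 with chloroacetic acid (PPh3, DIAD) would give the inverted benzyl (R)-3-({2,4-bis(benzyloxy)-6-[(S)-2-(2-chloroacetoxy)propyl]benzoyl}oxy)butanoate F8. Thiourea (NaHCO3, EtOH, 50 °C) would remove the chloroacetyl group selectively to give benzyl (R)-3-({2,4-bis(benzyloxy)-6-[(S)-2-hydroxypropyl]benzoyl}oxy)butanoate F9. A second Mitsunobu reaction of F9 with 24 as the nucleophile would give 25 with the (R) configuration restored, and 24 is never activated at its carbonyl.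

## Further compounds

F1 | step 5 | benzyl 6-{(R)-2-[(tert-butyldimethylsilyl)oxy]propyl}-2,4-dioxocyclohexane-1-carboxylate | C[C@@H](O[Si](C)(C)C(C)(C)C)CC1CC(=O)CC(=O)C1C(=O)OCc1ccccc1
F2 | step 5 | benzyl 6-{(R)-2-[(tert-butyldimethylsilyl)oxy]propyl}-2,4-dihydroxybenzoate | C[C@@H](O[Si](C)(C)C(C)(C)C)Cc1cc(O)cc(O)c1C(=O)OCc1ccccc1
F3 | step 5 | 6-{(R)-2-[(tert-butyldimethylsilyl)oxy]propyl}-2,4-dihydroxybenzoic acid | C[C@@H](O[Si](C)(C)C(C)(C)C)Cc1cc(O)cc(O)c1C(=O)O
F4 | step 5 | benzyl (S)-3-hydroxybutanoate | C[C@H](O)CC(=O)OCc1ccccc1
F5 | step 6 | benzyl (R)-3-({2,4-dihydroxy-6-[(R)-2-hydroxypropyl]benzoyl}oxy)butanoate | C[C@@H](O)Cc1cc(O)cc(O)c1C(=O)O[C@H](C)CC(=O)OCc1ccccc1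
F6 | step 13 | (R)-3-hydroxy-N-methoxy-N-methylbutanamide | C[C@@H](O)CC(=O)N(C)OC
F7 | step 13 | (R)-pent-4-en-2-yl 2,4-bis(benzyloxy)-6-[(R)-4-hydroxy-2-oxopentyl]benzoate | C[C@@H](O)CC(=O)Cc1cc(OCc2ccccc2)cc(OCc2ccccc2)c1C(=O)O[C@H](C)CC=C
F8 | step 16 | benzyl (R)-3-({2,4-bis(benzyloxy)-6-[(S)-2-(2-chloroacetoxy)propyl]benzoyl}oxy)butanoate | C[C@H](OC(=O)CCl)Cc1cc(OCc2ccccc2)cc(OCc2ccccc2)c1C(=O)O[C@H](C)CC(=O)OCc1ccccc1
F9 | step 16 | benzyl (R)-3-({2,4-bis(benzyloxy)-6-[(S)-2-hydroxypropyl]benzoyl}oxy)butanoate | C[C@H](O)Cc1cc(OCc2ccccc2)cc(OCc2ccccc2)c1C(=O)O[C@H](C)CC(=O)OCc1ccccc1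
A1 | alternative 1 | 2-(tert-butyldimethylsilyl)-1,3-dithiane | CC(C)(C)[Si](C)(C)C1SCCCS1
A2 | alternative 1 | (R)-propylene oxide | C[C@@H]1CO1
A3 | alternative 1 | 1,5-bis(benzyloxy)-2-bromo-3-(bromomethyl)benzene | BrCc1cc(OCc2ccccc2)cc(OCc2ccccc2)c1Br
A4 | alternative 1 | 2-{[3,5-bis(benzyloxy)-2-bromophenyl]methyl}-2-{(R)-2-[(tert-butyldimethylsilyl)oxy]propyl}-1,3-dithiane | C[C@H](CC1(Cc2cc(OCc3ccccc3)cc(OCc3ccccc3)c2Br)SCCCS1)O[Si](C)(C)C(C)(C)C
A5 | alternative 2 | (R)-4-(benzyloxy)-4-oxobutan-2-yl (R)-5-[(tert-butyldimethylsilyl)oxy]hex-2-ynoate | C[C@@H](O[Si](C)(C)C(C)(C)C)CC#CC(=O)O[C@H](C)CC(=O)OCc1ccccc1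
A6 | alternative 2 | 1,3-bis(trimethylsilyloxy)-5,5-dimethylcyclohexa-1,3-diene | C[Si](C)(C)OC1=CC(O[Si](C)(C)C)=CC(C)(C)C1
A7 | alternative 2 | benzyl (R)-3-[(6-{(R)-2-[(tert-butyldimethylsilyl)oxy]propyl}-2,4-dihydroxybenzoyl)oxy]butanoate (identical with 12) | C[C@@H](O[Si](C)(C)C(C)(C)C)Cc1cc(O)cc(O)c1C(=O)O[C@H](C)CC(=O)OCc1ccccc1
A8 | alternative 3 | 6-[5-(2-{(R)-2-[(tert-butyldimethylsilyl)oxy]propyl}-1,3-dioxolan-2-yl)-2,4-dioxopentyl]-2,2-dimethyl-4H-1,3-dioxin-4-one | CC1(C)OC(=O)C=C(CC(=O)CC(=O)CC2(C[C@@H](C)O[Si](C)(C)C(C)(C)C)OCCO2)O1
A9 | alternative 3 | benzyl (R)-3-({2,4-bis(benzyloxy)-6-[(R)-2-{[(R)-3-hydroxybutanoyl]oxy}propyl]benzoyl}oxy)butanoate | C[C@@H](O)CC(=O)O[C@H](C)Cc1cc(OCc2ccccc2)cc(OCc2ccccc2)c1C(=O)O[C@H](C)CC(=O)OCc1ccccc1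
A10 | alternative 3 | full skeleton with free ring B phenols, C9 dioxolane, C11 silyl ether and benzyl groups on ring A and the terminal acid | C[C@@H](O[Si](C)(C)C(C)(C)C)CC1(Cc2cc(O)cc(O)c2C(=O)O[C@H](C)CC(=O)O[C@H](C)Cc2cc(OCc3ccccc3)cc(OCc3ccccc3)c2C(=O)O[C@H](C)CC(=O)OCc2ccccc2)OCCO1
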